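**Retrosynthetic overview**
1. The tertiary alcohol is unveiled last, by MeMgBr addition to a methyl ketone. This keeps the acid-labile benzylic C–O bond away from acid while a free tertiary OH is present.
2. Key disconnection: the Ca–Cc bond joining the two monomer halves. It is made by a 6-exo-trig radical conjugate cyclisation of a Ca radical onto an enone tethered through the Cb–O bond. This closes the last ring and sets Ca and Cc.
3. The Cb–O tether comes from SN2 opening of enantioenriched N-methylflindersine 3,4-epoxide by the 4-OH of a 3-(3-oxobutenyl)quinolone. The C-3 OH that remains is the radical precursor.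
4. The epoxide comes from Jacobsen epoxidation of N-methylflindersine, itself a formal [3+3] of 4-hydroxy-1-methyl-2-quinolone with prenal. The enone partner comes from the same quinolone and but-3-yn-2-one.
5. Ring order: both quinolones (N-methylaniline + malonic acid), then the dimethylpyran ring, then the central dihydropyran ring.

**Labels and assumption:** Ca is the CH next to CMe2 (C-3 of the pyran unit), Cb is the O-bearing CH (C-4), and Cc is the CH carrying the side chain. Read from the SMILES, the target is Ca R, Cb S, Cc R (Ha/Hb cis, Hc trans to Ha). I assume the (S,S)-Mn(salen) catalyst epoxidises N-methylflindersine with the same facial sense as 2,2-dimethylchromenes, that is (S,S) gives (3S,4S).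

**Step 1**
Reactants: 1 N-methylaniline; 2 malonic acid
Product: 4 4-hydroxy-1-methylquinolin-2(1H)-one, via N-methyl-N-phenylmalonamic acid 3 (not isolated)
Conditions: POCl3 (3 equiv), 95 °C, 2 h; ice, aq NaOH, then HCl
Reagents that add atoms: none
Why: N-acylation followed by POCl3-promoted intramolecular Friedel–Crafts acylation is the standard 4-hydroxy-2-quinolone synthesis from an N-alkylaniline and malonic acid; no stereocentre is formed.

**Step 2**
Reactants: 4 4-hydroxy-1-methylquinolin-2(1H)-one; 5 3-methylbut-2-enal (prenal)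
Product: 7 N-methylflindersine, via prenylidenequinolinedione 6 (not isolated)
Conditions: ethylenediammonium diacetate (10 mol %), MeOH, reflux, 6 h
Reagents that add atoms: none
Why: Knoevenagel condensation gives 1-oxatriene 6, which closes by oxa-6π electrocyclisation (formal [3+3] annulation), the established entry to this pyranoquinolone; no stereocentre is formed.

**Step 3**
Reactants: 7 N-methylflindersine
Product: 8 (3S,4S)-3,4-epoxy-3,4-dihydro-N-methylflindersine
Conditions: (S,S)-Jacobsen Mn(salen)Cl (4 mol %), 4-phenylpyridine N-oxide (20 mol %), aq NaOCl (pH 11.3, 1.5 equiv), CH2Cl2, 0 °C; recrystallise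
Reagents that add atoms: sodium hypochlorite, [Na+].[O-]Cl
Why: Jacobsen–Katsuki epoxidation works best on cis-alkenes in 2,2-dimethylchromene-type rings (typically >95 % ee), and the catalyst fixes the face and hence the absolute configuration of the whole route.

**Step 4**
Reactants: 4 4-hydroxy-1-methylquinolin-2(1H)-one; 9 but-3-yn-2-one
Product: 10 (E)-4-hydroxy-1-methyl-3-(3-oxobut-1-en-1-yl)quinolin-2(1H)-one
Conditions: 9 (1.3 equiv), Et3N (20 mol %), MeCN, 0 to 40 °C
Reagents that add atoms: none
Why: This is a Michael addition of the nucleophilic C-3 of the vinylogous acid to a terminal ynone; the ynone is far more electrophilic than the product enone, so mono-addition wins, and amine-catalysed equilibration gives the E-enone.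

**Step 5**
Reactants: 8 (3S,4S)-epoxide; 10 enone-quinolone
Product: 11 (3S,4R)-3-hydroxy-2,2,6-trimethyl-4-{[1-methyl-2-oxo-3-((E)-3-oxobut-1-enyl)-1,2-dihydroquinolin-4-yl]oxy}-3,4-dihydro-2H-pyrano[3,2-c]quinolin-5(6H)-one (trans)
Conditions: 10 (1.1 equiv), Cs2CO3 (0.3 equiv), DMF, 60 °C; chromatography
Reagents that add atoms: none
Why: In this base-catalysed SN2 epoxide opening (the chroman-3-ol type trans-opening) the C-3-blocked quinolonate attacks through O-4 at the benzylic, less hindered C-4 with inversion, which sets the Cb–O stereocentre and leaves the C-3 OH trans.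

**Step 6 (key step)**
Reactants: 11 trans-hydroxy ether
Product: 13 cis-fused hexacyclic methyl ketone (Ca R; Cb S; Cc R), via benzoxazoline orthoamide 12 (not isolated)
Conditions: (i) 5,7-di-t-Bu-3-Ph-benzoxazolium BF4 (1.2 equiv), pyridine (1.2 equiv), MTBE/CH2Cl2, rt, 30 min; (ii) [Ir(ppy)2(dtbbpy)]PF6 (2 mol %), n-Bu4NOBz (20 mol %), MTBE/DMA 4:1, 0.01 M, 450 nm LEDs, 0 °C
Reagents that add atoms: 5,7-di-tert-butyl-3-phenylbenzoxazol-3-ium tetrafluoroborate, CC(C)(C)c1cc(C(C)(C)C)c2oc[n+](-c3ccccc3)c2c1.F[B-](F)(F)F (its atoms are in 12 only; none stay in 13)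
Why: This is a photoredox deoxygenative Giese reaction run intramolecularly as a 6-exo-trig radical conjugate cyclisation: oxidation, deprotonation and β-scission of 12 release the nucleophilic secondary Ca radical, which adds to the enone β-carbon, and Ir(II) then reduces the α-keto radical before protonation; the pseudo-axial Cb–O tether (A1,3 strain with the peri C-5 carbonyl) can deliver the acceptor only to its own face, so Ca–Cc forms cis to O (Ca R), and in the half-chair transition state the enone arm lies anti to the gem-dimethyl group and out of the plane of the C-2' carbonyl, which gives Cc R.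

**Step 7**
Reactants: 13 hexacyclic methyl ketone
Product: 14 target alcohol (Ca R; Cb S; Cc R)
Conditions: MeMgBr (1.5 equiv), LaCl3·2LiCl (30 mol %), THF, −78 to −40 °C; then H2O
Reagents that add atoms: methylmagnesium bromide, C[Mg]Br
Why: Grignard 1,2-addition occurs at the only reactive carbonyl because the two quinolone vinylogous-carbamate carbonyls are inert at low temperature, and no stereocentre is touched under these basic conditions.

**Compound list**
1 | N-methylaniline | CNc1ccccc1 | starting material
2 | malonic acid | OC(=O)CC(=O)O | starting material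
3 | N-methyl-N-phenylmalonamic acid | CN(c1ccccc1)C(=O)CC(=O)O | intermediate
4 | 4-hydroxy-1-methylquinolin-2(1H)-one | Cn1c(=O)cc(O)c2ccccc21 | intermediate
5 | 3-methylbut-2-enal | CC(C)=CC=O | starting material
6 | 1-methyl-3-(3-methylbut-2-en-1-ylidene)quinoline-2,4(1H,3H)-dione | CN1C(=O)C(=CC=C(C)C)C(=O)c2ccccc21 | intermediate
7 | N-methylflindersine (2,2,6-trimethyl-2,6-dihydro-5H-pyrano[3,2-c]quinolin-5-one) | Cn1c(=O)c2c(c3ccccc31)OC(C)(C)C=C2 | intermediate
8 | (3S,4S)-3,4-epoxy-3,4-dihydro-N-methylflindersine | Cn1c(=O)c2c(c3ccccc31)OC(C)(C)[C@H]1O[C@H]12 | intermediate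
9 | but-3-yn-2-one | CC(=O)C#C | starting material
10 | (E)-4-hydroxy-1-methyl-3-(3-oxobut-1-en-1-yl)quinolin-2(1H)-one | Cn1c(=O)c(/C=C/C(C)=O)c(O)c2ccccc21 | intermediate
11 | (3S,4R)-trans-3-hydroxy-4-(quinolon-4-yloxy) ether | Cn1c(=O)c2c(c3ccccc31)OC(C)(C)[C@@H](O)[C@@H]2Oc1c(/C=C/C(C)=O)c(=O)n(C)c2ccccc12 | intermediate
12 | O-3 benzoxazoline orthoamide of 11 | Cn1c(=O)c2c(c3ccccc31)OC(C)(C)[C@@H](OC1Oc3c(C(C)(C)C)cc(C(C)(C)C)cc3N1c1ccccc1)[C@@H]2Oc1c(/C=C/C(C)=O)c(=O)n(C)c2ccccc12 | intermediate
13 | cis-fused hexacyclic methyl ketone (Ca R, Cb S, Cc R) | Cn1c(=O)c2c(c3ccccc31)OC(C)(C)[C@H]1[C@@H]2Oc2c(c(=O)n(C)c3ccccc23)[C@@H]1CC(C)=O | intermediate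
14 | target tertiary alcohol (Ca R, Cb S, Cc R) | Cn1c(=O)c2c(c3ccccc31)OC(C)(C)[C@H]1[C@@H]2Oc2c(c(=O)n(C)c3ccccc23)[C@@H]1CC(C)(C)O | target

**Total steps:** 7. **Longest linear sequence:** 6 (steps 1, 2, 3, 5, 6, 7).

**Three steps most likely to fail**

*Step 6.*
- Risk: the Ca radical carries a β-aryloxy group aligned with its SOMO. It may fragment, homolytically or heterolytically, back to 7 and 10, or be reduced before it cyclises.
- Low temperature, low polarity and the activated acceptor are chosen to counter this.
- Fallback: it sets out from 7 (and uses 10) and comes back at 13. The C–C bond is made before the C–O bond, so the radical carries only a non-fragmenting β-methoxy group.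
  - 7 is epoxidised with the (R,R)-catalyst to the (3R,4R)-epoxide F1.
  - Acid-catalysed methanolysis gives trans-(3R,4S)-3-hydroxy-4-methoxy-dihydro-N-methylflindersine F2.
  - Its benzoxazoline orthoamide F3 releases the Ca radical under the same photoredox conditions.
  - The radical adds intermolecularly, anti to OMe, to 10 (3 equiv) to give the open Giese adduct F4. The Cc epimer is separated.
  - Catalytic Sc(OTf)3 in CH2Cl2 ionises the benzylic C-4–OMe bond, and the 4'-OH closes cis to the new C–C bond to give 13.
  - The opposite catalyst enantiomer is needed here because Ca is set anti to the C-4 oxygen and Cb is then reset.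

*Step 5.*
- Risk: the delocalised anion of 10 may be too weak a nucleophile for the hindered epoxide. SN1 leakage would give the cis isomer, which would lead to the wrong enantiomeric series.
- Fallback: it sets out from 8 and 10 and comes back at 11. The nucleophile and electrophile roles are swapped.
  - 8 is hydrolysed (H2O/THF, cat. HClO4) to the trans-(3S,4R)-diol F5.
  - 10 is converted with TsCl/Et3N into the 4-tosyloxyquinolone F6.
  - The less hindered benzylic C-4 alkoxide of F5 (Cs2CO3, MeCN) displaces tosylate at C-4' by addition–elimination.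
  - The stereodefined C-4–O bond is never broken.

*Step 4.*
- Risk: O-vinylation may compete with C-addition, and a second molecule of 4 may add to 10 to give a warfarin-type 2:1 adduct.
- Fallback: it sets out from 4 and comes back at 10.
  - 4 is iodinated (NIS, MeCN) to 4-hydroxy-3-iodo-1-methylquinolin-2(1H)-one F7.
  - Heck coupling with but-3-en-2-one (Pd(OAc)2, P(o-tol)3, Et3N, DMF, 80 °C) gives only the E-enone 10, with no free C-3 nucleophile present.

**Further compounds**
F1 | step 6 | (3R,4R)-3,4-epoxy-3,4-dihydro-N-methylflindersine | Cn1c(=O)c2c(c3ccccc31)OC(C)(C)[C@@H]1O[C@@H]12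
F2 | step 6 | (3R,4S)-3-hydroxy-4-methoxy-2,2,6-trimethyl-3,4-dihydro-2H-pyrano[3,2-c]quinolin-5(6H)-one | Cn1c(=O)c2c(c3ccccc31)OC(C)(C)[C@H](O)[C@H]2OC
F3 | step 6 | O-3 benzoxazoline orthoamide of F2 | Cn1c(=O)c2c(c3ccccc31)OC(C)(C)[C@H](OC1Oc3c(C(C)(C)C)cc(C(C)(C)C)cc3N1c1ccccc1)[C@H]2OC
F4 | step 6 | open Giese adduct (Ca R, Cb R, Cc R) | Cn1c(=O)c2c(c3ccccc31)OC(C)(C)[C@@H]([C@H]2OC)[C@@H](CC(C)=O)c1c(O)c2ccccc2n(C)c1=O
F5 | step 5 | (3S,4R)-3,4-dihydroxy-2,2,6-trimethyl-3,4-dihydro-2H-pyrano[3,2-c]quinolin-5(6H)-one | Cn1c(=O)c2c(c3ccccc31)OC(C)(C)[C@@H](O)[C@@H]2O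
F6 | step 5 | (E)-1-methyl-2-oxo-3-(3-oxobut-1-en-1-yl)-1,2-dihydroquinolin-4-yl 4-methylbenzenesulfonate | Cn1c(=O)c(/C=C/C(C)=O)c(OS(=O)(=O)c2ccc(C)cc2)c2ccccc21
F7 | step 4 | 4-hydroxy-3-iodo-1-methylquinolin-2(1H)-one | Cn1c(=O)c(I)c(O)c2ccccc21
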